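Cuts: the three aryl O–MOM bonds go first. C2–H is then traced back to a C2–O acetal carrying a chiral alcohol, and ring C is cut at C3–C4 and O1–C2 in one retro-[4+2]. On ring B, the C5'–CMe2 bond goes back to a 4'-O-prenyl ether, and the C1' side chain goes back to a formyl group plus one carbon.
Enabling feature: C3 lies between the benzylic C4H2 on resorcinol ring A and the C2H2–O1 unit. O1–C8a–C4a–C4 is therefore the oxa-diene of an o-quinone methide of ring A, and C2=C3 with ring B on C3 is a beta-aryl enol ether.
Forward order: rings A and B are bought as hydroxybenzaldehydes. Ring B is fully substituted first (O-prenylation, methylation, ortho-Claisen) and its CHO becomes an alkyne and then a Z-enol ether, while ring A becomes an O-Boc benzyl alcohol. Ring C is closed last, by the cycloaddition that also joins the two halves.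
Stereochemistry: C3 is the only stereocentre. It is set in the cycloaddition by the (1S,2R)-2-phenylcyclohexyl group on the enol ether oxygen, and the C2 centre formed alongside it is deleted by ionic reduction.

Key step: step 11

Assumption: the facial sense of the cycloaddition is taken from the s-trans shielding model described under step 11, in which the (1S,2R)-auxiliary leads to 3R. If the adduct proves to belong to the 3S series, the equally available (1R,2S)-alcohol is used and nothing else changes.

Step 1
Reactants: 1 2,3,4-trihydroxybenzaldehyde; 2 prenyl bromide (1-bromo-3-methylbut-2-ene)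
Product: 3 2,3-dihydroxy-4-(3-methylbut-2-enyloxy)benzaldehyde
Conditions: NaHCO3 (1.2 equiv), 2 (1.05 equiv), DMF, Ar, 25–40 °C
Reagents that add atoms: none
Why: Williamson etherification under a base too weak to ionise more than the 4-OH, which is the most acidic phenol because it is para-conjugated to the formyl group, whereas the 2-OH is held in a hydrogen bond to C=O and the 3-OH is not conjugated, so mono-O-prenylation at O4 should prevail.

Step 2
Reactants: 3 2,3-dihydroxy-4-(3-methylbut-2-enyloxy)benzaldehyde
Product: 4 2-hydroxy-3-(methoxymethoxy)-4-(3-methylbut-2-enyloxy)benzaldehyde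
Conditions: MOMCl (1.05 equiv), i-Pr2NEt (1.2 equiv), CH2Cl2, 0 °C
Reagents that add atoms: chloromethyl methyl ether (MOMCl), COCCl
Why: MOM protection by O-alkylation with an alpha-chloro ether under a non-ionising amine base, selective because the 2-OH stays locked in its hydrogen bond to the aldehyde while the 3-OH is free, the selectivity routinely used to protect O3 and O4 but not O2 of 2,3,4-trihydroxyaryl carbonyl compounds.

Step 3
Reactants: 4 2-hydroxy-3-(methoxymethoxy)-4-(3-methylbut-2-enyloxy)benzaldehyde
Product: 5 2-methoxy-3-(methoxymethoxy)-4-(3-methylbut-2-enyloxy)benzaldehyde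
Conditions: MeI, K2CO3, DMF, rt
Reagents that add atoms: iodomethane, CI
Why: Williamson methylation of the only remaining phenol, whose chelation is broken once carbonate in a dipolar aprotic solvent ionises it.

Step 4
Reactants: 5 2-methoxy-3-(methoxymethoxy)-4-(3-methylbut-2-enyloxy)benzaldehyde
Product: 7 4-hydroxy-2-methoxy-3-(methoxymethoxy)-5-(2-methylbut-3-en-2-yl)benzaldehyde, via ortho-dienone 6 (not isolated)
Conditions: PhNEt2, Ar, sealed tube, 190 °C
Reagents that add atoms: none
Why: Aromatic ortho-Claisen rearrangement: the [3,3] shift transfers the prenyl group with allylic inversion to C5, the only ortho carbon that carries hydrogen, and enolisation of dienone 6 (whose transient stereocentre vanishes) makes this path irreversible, whereas migration to the OMOM-bearing C3 can only revert, and the basic solvent holds back acid-promoted cyclisation of the new phenol onto the vinyl group.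

Step 5
Reactants: 7 4-hydroxy-2-methoxy-3-(methoxymethoxy)-5-(2-methylbut-3-en-2-yl)benzaldehyde
Product: 8 2-methoxy-3,4-bis(methoxymethoxy)-5-(2-methylbut-3-en-2-yl)benzaldehyde
Conditions: NaH, then MOMCl, THF, 0 °C to rt
Reagents that add atoms: chloromethyl methyl ether (MOMCl), COCCl
Why: MOM protection through the preformed sodium phenoxide, needed because this phenol is flanked by a quaternary carbon and an OMOM group, and tolerated by the non-enolisable aldehyde.

Step 6
Reactants: 8 2-methoxy-3,4-bis(methoxymethoxy)-5-(2-methylbut-3-en-2-yl)benzaldehyde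
Product: 9 1-ethynyl-2-methoxy-3,4-bis(methoxymethoxy)-5-(2-methylbut-3-en-2-yl)benzene
Conditions: Ohira-Bestmann reagent, K2CO3, MeOH, rt
Reagents that add atoms: dimethyl (1-diazo-2-oxopropyl)phosphonate (Ohira-Bestmann reagent), COP(=O)(OC)C(=[N+]=[N-])C(C)=O
Why: Ohira-Bestmann variant of the Seyferth-Gilbert homologation: methanolysis frees the diazomethylphosphonate anion, which olefinates the non-enolisable aldehyde, and loss of N2 with a 1,2-hydrogen shift gives the terminal alkyne, whose new carbon becomes C2, under mild base that leaves the MOM ethers and the vinyl group untouched.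

Step 7
Reactants: 9 1-ethynyl-2-methoxy-3,4-bis(methoxymethoxy)-5-(2-methylbut-3-en-2-yl)benzene; 10 (1S,2R)-trans-2-phenylcyclohexan-1-ol
Product: 11 1-{(Z)-2-[(1S,2R)-2-phenylcyclohexyloxy]ethenyl}-2-methoxy-3,4-bis(methoxymethoxy)-5-(2-methylbut-3-en-2-yl)benzene
Conditions: 10 (1.3 equiv), KOt-Bu (0.3 equiv), DMSO, Ar, 80 °C; chromatography on Et3N-deactivated silica to remove excess 10 and any E isomer
Reagents that add atoms: none
Why: Superbase-mediated anti-Markovnikov hydroalkoxylation of an aryl acetylene: the potassium alkoxide of 10 adds to the terminal carbon, the alpha-aryl vinyl anion develops anti to the incoming oxygen and is protonated before it inverts, so the kinetic Z-enol ether should form, while the quaternary allylic carbon rules out base isomerisation of the side chain and the two stereocentres of 10 are not involved.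

Step 8
Reactants: 12 2,4-dihydroxybenzaldehyde
Product: 13 2-hydroxy-4-(methoxymethoxy)benzaldehyde
Conditions: MOMCl (1.05 equiv), i-Pr2NEt (1.2 equiv), CH2Cl2, 0 °C
Reagents that add atoms: chloromethyl methyl ether (MOMCl), COCCl
Why: Regioselective MOM protection: the 4-OH is free and para-conjugated to the aldehyde whereas the 2-OH is hydrogen-bonded to it, a standard differentiation of this dihydroxybenzaldehyde.

Step 9
Reactants: 13 2-hydroxy-4-(methoxymethoxy)benzaldehyde
Product: 14 tert-butyl 2-formyl-5-(methoxymethoxy)phenyl carbonate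
Conditions: Boc2O, DMAP (cat.), i-Pr2NEt (cat.), THF, 0 °C to rt
Reagents that add atoms: di-tert-butyl dicarbonate (Boc2O), CC(C)(C)OC(=O)OC(=O)OC(C)(C)C
Why: DMAP-catalysed O-acylation with Boc2O, in which the acylpyridinium species is reactive enough to carbonate the chelated phenol and the by-products are volatile.

Step 10
Reactants: 14 tert-butyl 2-formyl-5-(methoxymethoxy)phenyl carbonate
Product: 15 tert-butyl 2-(hydroxymethyl)-5-(methoxymethoxy)phenyl carbonate
Conditions: BH3·THF, THF, 0 °C; then pH 7 buffer
Reagents that add atoms: none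
Why: Borane reduction of the aldehyde, chosen over borohydride because it leads to a neutral boron alkoxide rather than a free alkoxide, so the Boc group should not migrate and the quinone methide should not be released (and over-reduced) at this stage.

Step 11
Reactants: 11 1-{(Z)-2-[(1S,2R)-2-phenylcyclohexyloxy]ethenyl}-2-methoxy-3,4-bis(methoxymethoxy)-5-(2-methylbut-3-en-2-yl)benzene; 15 tert-butyl 2-(hydroxymethyl)-5-(methoxymethoxy)phenyl carbonate
Product: 18 (2R,3R)-cis-3-[2-methoxy-3,4-bis(methoxymethoxy)-5-(2-methylbut-3-en-2-yl)phenyl]-7-(methoxymethoxy)-2-{[(1S,2R)-2-phenylcyclohexyl]oxy}chroman, via magnesium phenoxide benzylic carbonate 16 (not isolated), via o-quinone methide 17 (not isolated)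
Conditions: 11 (1 equiv), 15 (2 equiv, in portions), t-BuMgCl (1 equiv per 15), toluene, −78 °C to rt
Reagents that add atoms: none
Why: t-BuMgCl deprotonates 15, the Boc group moves from the phenolic to the benzylic oxygen (16), and the magnesium phenoxide expels tert-butyl carbonate below room temperature to release o-quinone methide 17, which is consumed as it forms. The closest known reaction type is the inverse-electron-demand hetero-Diels-Alder reaction of such low-temperature o-quinone methides with enol ethers of trans-2-phenylcyclohexanol, and racemic cycloadditions of o-quinone methides with beta-aryl enol ethers are also known, so only the combination of the two is untried. The pyran ring closes by a concerted but asynchronous [4+2] cycloaddition in which the nucleophilic beta-carbon of 11 bonds to the methide CH2 (C3–C4) slightly ahead of O1–C2 bond formation, the polarity of both partners fixing the regiochemistry. Addition is suprafacial on the Z-alkene, so the C2 alkoxy and C3 aryl groups emerge cis, and C3 is controlled by the auxiliary: allylic 1,3-strain in the Z-enol ether enforces the s-trans C=C–O–C arrangement with the carbinol C–H in the alkene plane, the equatorial phenyl group covers one face, and attack on the open Re face of the beta-carbon gives 2R,3R. The step needs pi-facial selectivity, which rests on this conformational lock and on the geometric purity of 11 (the E isomer would deliver the opposite C3 configuration), and chemoselectivity, which is secured because 11 contains only one electron-rich alkene and its neopentyl-type vinyl group is inert to the electron-poor heterodiene. Endo or exo orientation has no consequence, since C4 is CH2 and C2 loses its substituent in step 12.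

Step 12
Reactants: 18 (2R,3R)-cis-3-[2-methoxy-3,4-bis(methoxymethoxy)-5-(2-methylbut-3-en-2-yl)phenyl]-7-(methoxymethoxy)-2-{[(1S,2R)-2-phenylcyclohexyl]oxy}chroman
Product: 20 (3R)-7-(methoxymethoxy)-3-[2-methoxy-3,4-bis(methoxymethoxy)-5-(2-methylbut-3-en-2-yl)phenyl]chroman, via cyclic oxocarbenium ion 19 (not isolated)
Conditions: Et3SiH (excess, present first), BF3·OEt2 (1.5 equiv), CH2Cl2, −78 °C; cold aqueous quench
Reagents that add atoms: none
Why: Ionic silane reduction of an acetal: BF3 binds the more basic exocyclic alkoxy oxygen, the auxiliary leaves and oxocarbenium ion 19 takes up hydride at C2, the aldehyde-derived acetal ionising far faster at −78 °C than the formaldehyde-derived MOM acetals, while the excess of silane present before the acid keeps 19 too short-lived to lose its C3 proton, so C3 stays R.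

Step 13
Reactants: 20 (3R)-7-(methoxymethoxy)-3-[2-methoxy-3,4-bis(methoxymethoxy)-5-(2-methylbut-3-en-2-yl)phenyl]chroman
Product: 21 (3R)-3-[3,4-dihydroxy-2-methoxy-5-(2-methylbut-3-en-2-yl)phenyl]chroman-7-ol (CNP0167796.1)
Conditions: HCl (0.5 M in MeOH), degassed, Ar, 40 °C
Reagents that add atoms: none
Why: Acid-catalysed transacetalisation of the three aryl MOM ethers to methanol; the monosubstituted, neopentyl-type alkene is not protonated by dilute acid at this temperature, so the 4'-OH should not cyclise onto it, exclusion of oxygen protects the catechol, and C3 carries no acidifying group and stays R.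

Compound list
1 | 2,3,4-trihydroxybenzaldehyde | O=Cc1ccc(O)c(O)c1O | starting material
2 | prenyl bromide (1-bromo-3-methylbut-2-ene) | CC(C)=CCBr | starting material
3 | 2,3-dihydroxy-4-(3-methylbut-2-enyloxy)benzaldehyde | O=Cc1ccc(OCC=C(C)C)c(O)c1O | intermediate
4 | 2-hydroxy-3-(methoxymethoxy)-4-(3-methylbut-2-enyloxy)benzaldehyde | O=Cc1ccc(OCC=C(C)C)c(OCOC)c1O | intermediate
5 | 2-methoxy-3-(methoxymethoxy)-4-(3-methylbut-2-enyloxy)benzaldehyde | O=Cc1ccc(OCC=C(C)C)c(OCOC)c1OC | intermediate
6 | ortho-dienone, not isolated: 6-methoxy-5-(methoxymethoxy)-3-(2-methylbut-3-en-2-yl)-4-oxocyclohexa-1,5-diene-1-carbaldehyde (racemic at C3) | O=CC1=CC(C(C)(C)C=C)C(=O)C(OCOC)=C1OC | intermediate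
7 | 4-hydroxy-2-methoxy-3-(methoxymethoxy)-5-(2-methylbut-3-en-2-yl)benzaldehyde | O=Cc1cc(C(C)(C)C=C)c(O)c(OCOC)c1OC | intermediate
8 | 2-methoxy-3,4-bis(methoxymethoxy)-5-(2-methylbut-3-en-2-yl)benzaldehyde | O=Cc1cc(C(C)(C)C=C)c(OCOC)c(OCOC)c1OC | intermediate
9 | 1-ethynyl-2-methoxy-3,4-bis(methoxymethoxy)-5-(2-methylbut-3-en-2-yl)benzene | C#Cc1cc(C(C)(C)C=C)c(OCOC)c(OCOC)c1OC | intermediate
10 | (1S,2R)-trans-2-phenylcyclohexan-1-ol | O[C@H]1CCCC[C@@H]1c1ccccc1 | starting material
11 | 1-{(Z)-2-[(1S,2R)-2-phenylcyclohexyloxy]ethenyl}-2-methoxy-3,4-bis(methoxymethoxy)-5-(2-methylbut-3-en-2-yl)benzene | C=CC(C)(C)c1cc(/C=C\O[C@H]2CCCC[C@@H]2c2ccccc2)c(OC)c(OCOC)c1OCOC | intermediate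
12 | 2,4-dihydroxybenzaldehyde | O=Cc1ccc(O)cc1O | starting material
13 | 2-hydroxy-4-(methoxymethoxy)benzaldehyde | O=Cc1ccc(OCOC)cc1O | intermediate
14 | tert-butyl 2-formyl-5-(methoxymethoxy)phenyl carbonate | O=Cc1ccc(OCOC)cc1OC(=O)OC(C)(C)C | intermediate
15 | tert-butyl 2-(hydroxymethyl)-5-(methoxymethoxy)phenyl carbonate | OCc1ccc(OCOC)cc1OC(=O)OC(C)(C)C | intermediate
16 | not isolated: chloromagnesium 2-[(tert-butoxycarbonyloxy)methyl]-5-(methoxymethoxy)phenoxide | CC(C)(C)OC(=O)OCc1ccc(OCOC)cc1O[Mg]Cl | intermediate
17 | o-quinone methide, not isolated: 3-(methoxymethoxy)-6-methylidenecyclohexa-2,4-dien-1-one | C=C1C=CC(OCOC)=CC1=O | intermediate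
18 | (2R,3R)-cis-3-[2-methoxy-3,4-bis(methoxymethoxy)-5-(2-methylbut-3-en-2-yl)phenyl]-7-(methoxymethoxy)-2-{[(1S,2R)-2-phenylcyclohexyl]oxy}chroman | [C@@H]1(O[C@H]2CCCC[C@@H]2c2ccccc2)Oc2cc(OCOC)ccc2C[C@@H]1c1cc(C(C)(C)C=C)c(OCOC)c(OCOC)c1OC | intermediate
19 | cyclic oxocarbenium ion (C2=O1+), not isolated: (3R)-3-aryl-7-(methoxymethoxy)-3,4-dihydrochromenylium, aryl as in 18 | C=CC(C)(C)c1cc([C@@H]2C=[O+]c3cc(OCOC)ccc3C2)c(OC)c(OCOC)c1OCOC | intermediate
20 | (3R)-7-(methoxymethoxy)-3-[2-methoxy-3,4-bis(methoxymethoxy)-5-(2-methylbut-3-en-2-yl)phenyl]chroman | C=CC(C)(C)c1cc([C@@H]2COc3cc(OCOC)ccc3C2)c(OC)c(OCOC)c1OCOC | intermediate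
21 | (3R)-3-[3,4-dihydroxy-2-methoxy-5-(2-methylbut-3-en-2-yl)phenyl]chroman-7-ol (CNP0167796.1) | C=CC(C)(C)c1cc([C@@H]2COc3cc(O)ccc3C2)c(OC)c(O)c1O | target

Total step count: 13. The synthesis is convergent: steps 1–7 build ring B, steps 8–10 build ring A, and steps 11–13 follow the union.
Longest linear sequence: 10 steps (1–7, then 11–13).

Steps most likely to fail

Step 11. The twisted, ortho-substituted Z-beta-aryl enol ether may capture the quinone methide too slowly, so that the methide oligomerises. Shielding by the phenyl group may also be incomplete, so that facial selectivity is poor. The fallback gives up the cycloaddition, makes C3–C4 by oxazolidinone-directed enolate benzylation and makes O1–C2 by Mitsunobu etherification. It sets out from 9 and 15 and returns to the route at 20. Anti-Markovnikov hydration of 9 ([CpRu(MeCN)3]PF6, 5,5'-bis(trifluoromethyl)-2,2'-bipyridine, aqueous NMP, rt) would give arylacetaldehyde F1. Pinnick oxidation (NaClO2, NaH2PO4, 2-methylbut-2-ene) would then give arylacetic acid F2, and PivCl/Et3N would give mixed pivalic anhydride F3. Lithiated (R)-4-benzyl-2-oxazolidinone would convert this into N-arylacetyl imide F4. An Appel reaction on 15 (CBr4, PPh3, CH2Cl2, 0 °C) would give benzylic bromide F5, which is used crude. The sodium Z-enolate of F4 (NaHMDS, THF, −78 °C) should be benzylated by F5 on the face away from the benzyl group of the oxazolidinone to give (2R)-benzylated imide F6. LiBH4 then releases Boc-protected primary alcohol F7, K2CO3/MeOH removes the aryl carbonate to give phenol alcohol F8, and PPh3/DIAD closes the pyran ring to 20 without touching the stereocentre.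

Step 7. The electron-rich aryl alkyne may resist alkoxide addition. At the higher temperature then required, Z-to-E isomerisation of the enol ether would erode the geometric purity on which C3 depends. The fallback replaces nucleophilic addition to the alkyne by stereoretentive C–O cross-coupling. It sets out from 8 and returns at 11. Stork-Zhao olefination of 8 ([Ph3PCH2I]I, NaHMDS, THF/DMPU, −78 °C) would give (Z)-vinyl iodide F9. This is coupled with 10 under copper catalysis (CuI, 3,4,7,8-tetramethyl-1,10-phenanthroline, Cs2CO3, toluene, 80 °C), with retention of the alkene geometry.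

Step 12. Three processes may interfere: endocyclic instead of exocyclic C–O cleavage, Lewis acid attack on the MOM acetals, and proton loss from C3 of the oxocarbenium ion with erosion of configuration. The fallback removes C2–O in two reductive stages that need no Lewis acid and no silane. It sets out from 18 and returns at 20. Mild hydrolysis (camphorsulfonic acid cat., aqueous THF, rt), which spares the slower formaldehyde acetals and frees 10, would give lactol F10. This is reduced at once with NaBH4 (EtOH, 0 °C), to limit enolisation of its open aldehyde form, giving phenol alcohol F8. Mitsunobu etherification (PPh3, DIAD, THF) then closes O1–C2 to give 20.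

Further compounds
F1 | step 11 | 2-[2-methoxy-3,4-bis(methoxymethoxy)-5-(2-methylbut-3-en-2-yl)phenyl]acetaldehyde | O=CCc1cc(C(C)(C)C=C)c(OCOC)c(OCOC)c1OC
F2 | step 11 | 2-[2-methoxy-3,4-bis(methoxymethoxy)-5-(2-methylbut-3-en-2-yl)phenyl]acetic acid | OC(=O)Cc1cc(C(C)(C)C=C)c(OCOC)c(OCOC)c1OC
F3 | step 11 | mixed anhydride of F2 and pivalic acid | CC(C)(C)C(=O)OC(=O)Cc1cc(C(C)(C)C=C)c(OCOC)c(OCOC)c1OC
F4 | step 11 | (4R)-4-benzyl-3-{2-[2-methoxy-3,4-bis(methoxymethoxy)-5-(2-methylbut-3-en-2-yl)phenyl]acetyl}oxazolidin-2-one | O=C(Cc1cc(C(C)(C)C=C)c(OCOC)c(OCOC)c1OC)N1C(=O)OC[C@H]1Cc1ccccc1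
F5 | step 11 | tert-butyl 2-(bromomethyl)-5-(methoxymethoxy)phenyl carbonate | BrCc1ccc(OCOC)cc1OC(=O)OC(C)(C)C
F6 | step 11 | (4R)-4-benzyl-3-{(2R)-3-[2-(tert-butoxycarbonyloxy)-4-(methoxymethoxy)phenyl]-2-[2-methoxy-3,4-bis(methoxymethoxy)-5-(2-methylbut-3-en-2-yl)phenyl]propanoyl}oxazolidin-2-one | O=C([C@H](Cc1ccc(OCOC)cc1OC(=O)OC(C)(C)C)c1cc(C(C)(C)C=C)c(OCOC)c(OCOC)c1OC)N1C(=O)OC[C@H]1Cc1ccccc1
F7 | step 11 | tert-butyl 2-{(2R)-3-hydroxy-2-[2-methoxy-3,4-bis(methoxymethoxy)-5-(2-methylbut-3-en-2-yl)phenyl]propyl}-5-(methoxymethoxy)phenyl carbonate | OC[C@H](Cc1ccc(OCOC)cc1OC(=O)OC(C)(C)C)c1cc(C(C)(C)C=C)c(OCOC)c(OCOC)c1OC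
F8 | step 11 | 2-{(2R)-3-hydroxy-2-[2-methoxy-3,4-bis(methoxymethoxy)-5-(2-methylbut-3-en-2-yl)phenyl]propyl}-5-(methoxymethoxy)phenol | OC[C@H](Cc1ccc(OCOC)cc1O)c1cc(C(C)(C)C=C)c(OCOC)c(OCOC)c1OC
F9 | step 7 | 1-[(Z)-2-iodoethenyl]-2-methoxy-3,4-bis(methoxymethoxy)-5-(2-methylbut-3-en-2-yl)benzene | I/C=C\c1cc(C(C)(C)C=C)c(OCOC)c(OCOC)c1OC
F10 | step 12 | (3R)-3-[2-methoxy-3,4-bis(methoxymethoxy)-5-(2-methylbut-3-en-2-yl)phenyl]-7-(methoxymethoxy)chroman-2-ol (anomeric mixture at C2) | OC1Oc2cc(OCOC)ccc2C[C@@H]1c1cc(C(C)(C)C=C)c(OCOC)c(OCOC)c1OC
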